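**Plan**

Locants follow the 1-benzoxepine skeleton of the target: O1, C2 (CH–CH2Br), C3 (C=CH2), C4 (CHOH), C5, C5a, C6 (CMe2), C7 (CHBr), C8, C9, C9a (C–CH3).
The retrosynthesis cuts C3–C4 of the oxepane first, then the ring-fusion bond C5a–C9a of the carbocycle, and last the C9a–O link that joins a bromo keto enoate to (R)-but-3-yne-1,2-diol.
Enabling feature: C9a is fully substituted and carries O1 and CH3, so it is the Markovnikov carbon of a 2-alkoxyalkene and a nucleophilic tertiary α-oxy radical. C5a lies β to C4, which at the ester level makes C5a the matched acceptor, so the hindered ether arises by C–C and not by C–O bond formation.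
Forward order: the two fragments are tied as a temporary 1,3-dioxolane, this ring is opened to an enol ether, hydrogen-atom transfer closes the cyclohexane, and the oxepane is closed last.
Stereochemistry: C7 comes from an organocatalytic α-bromination, C2 from the chiral pool (glycerate), C5a and C9a from a chair transition state governed by C7, and C4 from the final ring closure.

Key step: step 11

Remark 1: the sense of induction in step 2 is assumed to follow the usual shielding model for C2-symmetric 2,5-diarylpyrrolidines. If it is opposite, the antipodal catalyst is used.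
Remark 2: ketal 15 forms as both epimers at the ketal carbon. This has no consequence, because that carbon becomes planar in steps 10 and 11.

**Step 1**
Reactants: 1 methyl 3,3-dimethylpent-4-enoate
Product: 2 3,3-dimethylpent-4-enal
Conditions: DIBAL-H (1.05 equiv), CH2Cl2, −78 °C; aq. Rochelle salt
Reagents that add atoms: none
Why: Partial ester reduction should stop at the aldehyde because the tetrahedral aluminium hemiacetal survives at −78 °C until work-up.

**Step 2**
Reactants: 2 3,3-dimethylpent-4-enal
Product: 4 (R)-2-bromo-3,3-dimethylpent-4-en-1-ol, via bromoaldehyde 3 (not isolated)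
Conditions: (2S,5S)-2,5-diphenylpyrrolidine (20 mol %), PhCO2H (20 mol %), 4,4-dibromo-2,6-di-tert-butylcyclohexa-2,5-dienone, H2O, CH2Cl2/pentane, −40 °C; then NaBH4, MeOH, 0 °C
Reagents that add atoms: 4,4-dibromo-2,6-di-tert-butylcyclohexa-2,5-dienone, CC(C)(C)C1=CC(Br)(Br)C=C(C(C)(C)C)C1=O
Why: In this enamine-catalysed asymmetric α-bromination the phenyl group of the catalyst shields one enamine face and sets the future C7, and immediate borohydride reduction should prevent epimerisation of 3.

**Step 3**
Reactants: 4 (R)-2-bromo-3,3-dimethylpent-4-en-1-ol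
Product: 5 (R)-2-bromo-3,3-dimethylpent-4-enyl trifluoromethanesulfonate
Conditions: Tf2O, 2,6-lutidine, CH2Cl2, −78 °C
Reagents that add atoms: triflic anhydride, O=S(=O)(OS(=O)(=O)C(F)(F)F)C(F)(F)F
Why: O-sulfonylation of the primary alcohol leaves the C–Br stereocentre untouched and supplies a leaving group reactive enough for substitution at a β-branched carbon at low temperature.

**Step 4**
Reactants: 5 (R)-2-bromo-3,3-dimethylpent-4-enyl trifluoromethanesulfonate
Product: 7 (S)-5-bromo-6,6-dimethyloct-7-en-2-one, via alkylated hydrazone 6 (not isolated)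
Conditions: acetone N,N-dimethylhydrazone, n-BuLi, THF, 0 °C; then 5, −78 °C; then satd aq. oxalic acid, Et2O, rt
Reagents that add atoms: acetone N,N-dimethylhydrazone, CC(C)=NN(C)C; water, O
Why: Azaenolate (hydrazone) alkylation should proceed by SN2 at the primary triflate, far faster than at the neopentyl secondary bromide, and mild hydrolysis releases the methyl ketone with the stereocentre spatially unchanged.

**Step 5**
Reactants: 7 (S)-5-bromo-6,6-dimethyloct-7-en-2-one
Product: 9 (S)-3-bromo-2,2-dimethyl-6-oxoheptanal, via secondary ozonide 8 (not isolated)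
Conditions: O3, CH2Cl2, −78 °C; then PPh3, −78 °C to rt
Reagents that add atoms: ozone, [O-][O+]=O
Why: Ozonolysis with reductive work-up cleaves the only olefin, and the β-bromo aldehyde has no α-hydrogen and so cannot eliminate.

**Step 6**
Reactants: 9 (S)-3-bromo-2,2-dimethyl-6-oxoheptanal
Product: 10 methyl (2E,5S)-5-bromo-4,4-dimethyl-8-oxonon-2-enoate
Conditions: Ph3P=CHCO2Me, toluene, 90 °C
Reagents that add atoms: methyl (triphenylphosphoranylidene)acetate, COC(=O)C=P(c1ccccc1)(c1ccccc1)c1ccccc1
Why: A Wittig reaction with a stabilised ylide is E-selective, attacks the aldehyde and not the methyl ketone, and needs no base that could close a cyclopropane from the γ-bromo ketone.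

**Step 7**
Reactants: 11 methyl (S)-2,2-dimethyl-1,3-dioxolane-4-carboxylate
Product: 13 (R)-4-ethynyl-2,2-dimethyl-1,3-dioxolane, via glyceraldehyde acetonide 12 (not isolated)
Conditions: DIBAL-H, CH2Cl2, −78 °C; then MeOH, K2CO3, dimethyl (1-diazo-2-oxopropyl)phosphonate, −78 °C to rt
Reagents that add atoms: dimethyl (1-diazo-2-oxopropyl)phosphonate, CC(=O)C(=[N+]=[N-])P(=O)(OC)OC
Why: One-pot ester reduction and Ohira–Bestmann (Seyferth–Gilbert) homologation turns the carbonyl carbon into a terminal alkyne under conditions mild enough to keep the α-oxygenated stereocentre, whose descriptor changes only through the priority rules.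

**Step 8**
Reactants: 13 (R)-4-ethynyl-2,2-dimethyl-1,3-dioxolane
Product: 14 (R)-but-3-yne-1,2-diol
Conditions: Dowex 50WX8 (H+ form), MeOH/H2O, rt
Reagents that add atoms: none
Why: Acid hydrolysis of the acetonide breaks only the C–O bonds at the acetal carbon, so the carbinol configuration (future C2) is retained.

**Step 9**
Reactants: 10 methyl (2E,5S)-5-bromo-4,4-dimethyl-8-oxonon-2-enoate; 14 (R)-but-3-yne-1,2-diol
Product: 15 methyl (2E,5S)-5-bromo-7-[(4R)-4-ethynyl-2-methyl-1,3-dioxolan-2-yl]-4,4-dimethylhept-2-enoate (both epimers at the ketal carbon)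
Conditions: PPTS (cat.), benzene, reflux, Dean–Stark trap
Reagents that add atoms: none
Why: Acid-catalysed ketalisation joins the fragments through a temporary dioxolane ring and already forms the C9a–O1–C2 link while C9a is still unhindered, with enoate, bromide and alkyne inert.

**Step 10**
Reactants: 15 methyl (2E,5S)-5-bromo-7-[(4R)-4-ethynyl-2-methyl-1,3-dioxolan-2-yl]-4,4-dimethylhept-2-enoate
Product: 16 methyl (2E,5S)-5-bromo-8-{[(2R)-1-(tert-butyldimethylsilyloxy)but-3-yn-2-yl]oxy}-4,4-dimethylnona-2,8-dienoate
Conditions: TBSOTf, i-Pr2NEt, CH2Cl2, −20 to 0 °C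
Reagents that add atoms: tert-butyldimethylsilyl triflate, CC(C)(C)[Si](C)(C)OS(=O)(=O)C(F)(F)F
Why: In this silyl triflate/amine opening of a ketal to an enol ether the silyl cation should bind the less hindered and more basic primary oxygen, so that this C–O bond ionises and the amine removes a methyl proton; an internal enol ether isomer, if formed, would lead to the same radical in step 11.

**Step 11**
Reactants: 16 methyl (2E,5S)-5-bromo-8-{[(2R)-1-(tert-butyldimethylsilyloxy)but-3-yn-2-yl]oxy}-4,4-dimethylnona-2,8-dienoate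
Product: 18 methyl 2-[(1S,2S,5S)-5-bromo-2-{[(2R)-1-(tert-butyldimethylsilyloxy)but-3-yn-2-yl]oxy}-2,6,6-trimethylcyclohexyl]acetate, via tertiary alkoxyalkyl radical 17 (not isolated)
Conditions: Fe(acac)3 (30 mol %), PhSiH2(Oi-Pr), Na2HPO4, i-PrOH/THF, 0.01 M, rt
Reagents that add atoms: none
Why: An iron hydride formed from Fe(acac)3 and the silane transfers a hydrogen atom to the terminal carbon of the electron-rich enol ether and gives the tertiary α-oxy radical 17, which adds to the β-carbon of the enoate, after which the α-ester radical is reduced by divalent iron and protonated by the alcohol. The closest known reaction type is the iron-catalysed reductive coupling of heteroatom-substituted donor olefins with acceptor olefins, a Giese addition started by metal-hydride hydrogen-atom transfer, run here intramolecularly. The only ring closed is the cyclohexane, in a 6-exo-trig mode that the C6 gem-dimethyl group should accelerate (Thorpe–Ingold effect). C5a should be set by a chair transition state in which the C7 bromine and the acrylate arm are both equatorial. C9a should be set in the same chair, because the branched alkoxy group, held in the nodal plane of the conjugated radical, can rest over C5a–H only when oxygen is equatorial, whereas an axial oxygen would press it against the axial C6 methyl group or the acrylate arm, so the small CH3 takes the axial site and O1 ends trans to C5. The step needs hydrogen-atom transfer to the enol ether rather than to the enoate or the alkyne, which the higher reactivity of 1,1-disubstituted donor olefins should secure, and ring closure faster than reduction of 17, which the polarity match, the dilution and the low stationary hydride concentration favour.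

**Step 12**
Reactants: 18 methyl 2-[(1S,2S,5S)-5-bromo-2-{[(2R)-1-(tert-butyldimethylsilyloxy)but-3-yn-2-yl]oxy}-2,6,6-trimethylcyclohexyl]acetate
Product: 19 methyl 2-[(1S,2S,5S)-5-bromo-2-{[(2R)-1-bromobut-3-yn-2-yl]oxy}-2,6,6-trimethylcyclohexyl]acetate
Conditions: Ph3PBr2, CH2Cl2, 0 °C to rt
Reagents that add atoms: dibromotriphenylphosphorane, BrP(Br)(c1ccccc1)(c1ccccc1)c1ccccc1
Why: This Appel-type direct conversion of a primary silyl ether into the bromide activates oxygen as a phosphonium and displaces it by bromide at CH2 under neutral conditions, so C2 and the tertiary ether should be untouched.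

**Step 13**
Reactants: 19 methyl 2-[(1S,2S,5S)-5-bromo-2-{[(2R)-1-bromobut-3-yn-2-yl]oxy}-2,6,6-trimethylcyclohexyl]acetate
Product: 21 methyl 2-[(1S,2S,5S)-5-bromo-2-{[(2S)-1-bromo-3-iodobut-3-en-2-yl]oxy}-2,6,6-trimethylcyclohexyl]acetate, via iodovinylborane 20 (not isolated)
Conditions: B-iodo-9-BBN, pentane/CH2Cl2, −20 °C; then AcOH, 0 °C
Reagents that add atoms: B-iodo-9-borabicyclo[3.3.1]nonane, IB1C2CCCC1CCC2
Why: Haloboration of the terminal alkyne adds B–I syn with iodine at the internal carbon, and protodeboronation with retention gives the 2-iodo-1-alkene; the low temperature should spare ester and ether, and the C2 descriptor changes only through the priority rules.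

**Step 14**
Reactants: 21 methyl 2-[(1S,2S,5S)-5-bromo-2-{[(2S)-1-bromo-3-iodobut-3-en-2-yl]oxy}-2,6,6-trimethylcyclohexyl]acetate
Product: 22 2-[(1S,2S,5S)-5-bromo-2-{[(2S)-1-bromo-3-iodobut-3-en-2-yl]oxy}-2,6,6-trimethylcyclohexyl]acetaldehyde
Conditions: DIBAL-H (1.1 equiv), toluene, −78 °C; aq. Rochelle salt
Reagents that add atoms: none
Why: Partial ester reduction lowers the activating carbonyl of the key step to the aldehyde level needed at C4, and the carbon–halogen bonds are inert to DIBAL-H at −78 °C.

**Step 15**
Reactants: 22 2-[(1S,2S,5S)-5-bromo-2-{[(2S)-1-bromo-3-iodobut-3-en-2-yl]oxy}-2,6,6-trimethylcyclohexyl]acetaldehyde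
Product: 24 (2R,4R,5aS,7S,9aS)-7-bromo-2-(bromomethyl)-6,6,9a-trimethyl-3-methylidenedecahydro-1-benzoxepin-4-ol, via alkenylchromium species 23 (not isolated)
Conditions: CrCl2 (excess), NiCl2 (cat.), DMSO/THF, 0.005 M, rt; aq. work-up
Reagents that add atoms: none
Why: In this intramolecular Nozaki–Hiyama–Kishi reaction only the alkenyl iodide is metalated, since alkyl bromides are inert to CrCl2, and 23 should add to the aldehyde through a seven-membered transition state that turns the bulky chromium alkoxide to the ring face opposite the axial 9a-methyl and 2-bromomethyl groups, giving the (4R)-alcohol next to the exocyclic methylene group.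

**Compound list**

1 | methyl 3,3-dimethylpent-4-enoate | C=CC(C)(C)CC(=O)OC | starting material
2 | 3,3-dimethylpent-4-enal | C=CC(C)(C)CC=O | intermediate
3 | (R)-2-bromo-3,3-dimethylpent-4-enal | C=CC(C)(C)[C@@H](Br)C=O | intermediate
4 | (R)-2-bromo-3,3-dimethylpent-4-en-1-ol | C=CC(C)(C)[C@@H](Br)CO | intermediate
5 | (R)-2-bromo-3,3-dimethylpent-4-enyl trifluoromethanesulfonate | C=CC(C)(C)[C@@H](Br)COS(=O)(=O)C(F)(F)F | intermediate
6 | (S)-5-bromo-6,6-dimethyloct-7-en-2-one N,N-dimethylhydrazone | C=CC(C)(C)[C@@H](Br)CCC(C)=NN(C)C | intermediate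
7 | (S)-5-bromo-6,6-dimethyloct-7-en-2-one | C=CC(C)(C)[C@@H](Br)CCC(C)=O | intermediate
8 | (5S)-5-bromo-6-methyl-6-(1,2,4-trioxolan-3-yl)heptan-2-one (secondary ozonide) | C1OOC(O1)C(C)(C)[C@@H](Br)CCC(C)=O | intermediate
9 | (S)-3-bromo-2,2-dimethyl-6-oxoheptanal | O=CC(C)(C)[C@@H](Br)CCC(C)=O | intermediate
10 | methyl (2E,5S)-5-bromo-4,4-dimethyl-8-oxonon-2-enoate | COC(=O)/C=C/C(C)(C)[C@@H](Br)CCC(C)=O | intermediate
11 | methyl (S)-2,2-dimethyl-1,3-dioxolane-4-carboxylate | CC1(C)O[C@H](C(=O)OC)CO1 | starting material
12 | (S)-2,2-dimethyl-1,3-dioxolane-4-carbaldehyde | CC1(C)O[C@H](C=O)CO1 | intermediate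
13 | (R)-4-ethynyl-2,2-dimethyl-1,3-dioxolane | CC1(C)O[C@H](C#C)CO1 | intermediate
14 | (R)-but-3-yne-1,2-diol | O[C@H](C#C)CO | intermediate
15 | methyl (2E,5S)-5-bromo-7-[(4R)-4-ethynyl-2-methyl-1,3-dioxolan-2-yl]-4,4-dimethylhept-2-enoate (both ketal epimers) | COC(=O)/C=C/C(C)(C)[C@@H](Br)CCC1(C)OC[C@@H](C#C)O1 | intermediate
16 | methyl (2E,5S)-5-bromo-8-{[(2R)-1-(tert-butyldimethylsilyloxy)but-3-yn-2-yl]oxy}-4,4-dimethylnona-2,8-dienoate | COC(=O)/C=C/C(C)(C)[C@@H](Br)CCC(=C)O[C@H](C#C)CO[Si](C)(C)C(C)(C)C | intermediate
17 | tertiary α-alkoxyalkyl radical formed from 16 by hydrogen-atom uptake at the terminal enol ether carbon | COC(=O)/C=C/C(C)(C)[C@@H](Br)CC[C](C)O[C@H](C#C)CO[Si](C)(C)C(C)(C)C | intermediate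
18 | methyl 2-[(1S,2S,5S)-5-bromo-2-{[(2R)-1-(tert-butyldimethylsilyloxy)but-3-yn-2-yl]oxy}-2,6,6-trimethylcyclohexyl]acetate | COC(=O)C[C@H]1C(C)(C)[C@@H](Br)CC[C@]1(C)O[C@H](C#C)CO[Si](C)(C)C(C)(C)C | intermediate
19 | methyl 2-[(1S,2S,5S)-5-bromo-2-{[(2R)-1-bromobut-3-yn-2-yl]oxy}-2,6,6-trimethylcyclohexyl]acetate | COC(=O)C[C@H]1C(C)(C)[C@@H](Br)CC[C@]1(C)O[C@H](C#C)CBr | intermediate
20 | (Z)-2-iodoalkenyl-9-BBN adduct of 19 (iodine and boron cis) | COC(=O)C[C@H]1C(C)(C)[C@@H](Br)CC[C@]1(C)O[C@H](C(/I)=C/B1C2CCCC1CCC2)CBr | intermediate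
21 | methyl 2-[(1S,2S,5S)-5-bromo-2-{[(2S)-1-bromo-3-iodobut-3-en-2-yl]oxy}-2,6,6-trimethylcyclohexyl]acetate | COC(=O)C[C@H]1C(C)(C)[C@@H](Br)CC[C@]1(C)O[C@H](C(I)=C)CBr | intermediate
22 | 2-[(1S,2S,5S)-5-bromo-2-{[(2S)-1-bromo-3-iodobut-3-en-2-yl]oxy}-2,6,6-trimethylcyclohexyl]acetaldehyde | O=CC[C@H]1C(C)(C)[C@@H](Br)CC[C@]1(C)O[C@H](C(I)=C)CBr | intermediate
23 | alkenylchromium dichloride derived from 22 | O=CC[C@H]1C(C)(C)[C@@H](Br)CC[C@]1(C)O[C@H](C(=C)[Cr](Cl)Cl)CBr | intermediate
24 | (2R,4R,5aS,7S,9aS)-7-bromo-2-(bromomethyl)-6,6,9a-trimethyl-3-methylidenedecahydro-1-benzoxepin-4-ol | C=C1[C@H](O)C[C@H]2C(C)(C)[C@@H](Br)CC[C@]2(C)O[C@H]1CBr | target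

**Total step count:** 15
**Longest linear sequence:** 13 (steps 1–6 and 9–15)

**Steps most likely to fail**

Step 11. The facial selectivity at C9a may be poor if the alkoxy group takes the axial site. Radical 17 may also be reduced, or lose its propargylic O-substituent by β-scission, before the hindered bond forms. The fallback sets out from 10 and forms the same bond with a metal-bound oxygen. SmI2, MeOH, THF, 0 °C should effect a ketyl–olefin cyclisation through a chair in which trivalent samarium bridges the ketyl oxygen and the ester. This holds both groups equatorial and gives methyl 2-[(1S,2S,5S)-5-bromo-2-hydroxy-2,6,6-trimethylcyclohexyl]acetate F1. Ueno–Stork bromoacetalisation of the tertiary alcohol (NBS, ethyl vinyl ether, CH2Cl2, −20 °C) gives methyl 2-[(1S,2S,5S)-5-bromo-2-(2-bromo-1-ethoxyethoxy)-2,6,6-trimethylcyclohexyl]acetate F2. Lewis acid substitution of the ethoxy group (tributyl(ethynyl)stannane, BF3·OEt2, CH2Cl2, −78 °C) then installs the alkyne. C2 is not controlled on this path, so its epimer has to be separated. The fallback returns to the route at 19.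

Step 4. The basic azaenolate may cause E2 loss of triflate, may attack bromine with loss of both leaving groups, or may deprotonate the product so that a cyclopropane closes. The fallback sets out from 2 and replaces substitution by olefination. The bromination of step 2 is run without borohydride, and crude 3 is treated with 1-(triphenylphosphoranylidene)propan-2-one in CH2Cl2. This Wittig reaction gives (3E,5S)-5-bromo-6,6-dimethylocta-3,7-dien-2-one F3. Conjugate reduction with [(Ph3P)CuH]6 in toluene does not touch the isolated vinyl group. The fallback returns to the route at 7.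

Step 15. The facial selectivity at the aldehyde may be poor, or the equatorial alkoxide may be preferred. Either outcome would set C4 wrongly. The fallback sets out from 22 and sets C4 by reagent control after ring closure. The ring closure is accepted as it falls, and the epimer (2R,4S,5aS,7S,9aS)-7-bromo-2-(bromomethyl)-6,6,9a-trimethyl-3-methylidenedecahydro-1-benzoxepin-4-ol F4 is oxidised with Dess–Martin periodinane. This gives (2R,5aS,7S,9aS)-7-bromo-2-(bromomethyl)-6,6,9a-trimethyl-3-methylideneoctahydro-1-benzoxepin-4(5H)-one F5. Corey–Bakshi–Shibata reduction with the (S)-methyl oxazaborolidine and BH3·SMe2 treats the alkenyl side as the large group and should deliver the (4R)-alcohol. The fallback returns to the route at 24.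

**Further compounds**

F1 | step 11 | methyl 2-[(1S,2S,5S)-5-bromo-2-hydroxy-2,6,6-trimethylcyclohexyl]acetate | COC(=O)C[C@H]1C(C)(C)[C@@H](Br)CC[C@]1(C)O
F2 | step 11 | methyl 2-[(1S,2S,5S)-5-bromo-2-(2-bromo-1-ethoxyethoxy)-2,6,6-trimethylcyclohexyl]acetate (both acetal epimers) | COC(=O)C[C@H]1C(C)(C)[C@@H](Br)CC[C@]1(C)OC(CBr)OCC
F3 | step 4 | (3E,5S)-5-bromo-6,6-dimethylocta-3,7-dien-2-one | C=CC(C)(C)[C@@H](Br)/C=C/C(C)=O
F4 | step 15 | (2R,4S,5aS,7S,9aS)-7-bromo-2-(bromomethyl)-6,6,9a-trimethyl-3-methylidenedecahydro-1-benzoxepin-4-ol | C=C1[C@@H](O)C[C@H]2C(C)(C)[C@@H](Br)CC[C@]2(C)O[C@H]1CBr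
F5 | step 15 | (2R,5aS,7S,9aS)-7-bromo-2-(bromomethyl)-6,6,9a-trimethyl-3-methylideneoctahydro-1-benzoxepin-4(5H)-one | C=C1C(=O)C[C@H]2C(C)(C)[C@@H](Br)CC[C@]2(C)O[C@H]1CBr
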